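The cyclobutane is opened at its two cis edges, C2–C3 and C4–C1 (text labels: C1, C3 carry the aryl groups, C2, C4 the acyl groups). Each edge joins a benzylic carbon to a carbonyl-α carbon. An NH placed in both edges gives the precursor: the centrosymmetric, all-equatorial 3,6-diarylpiperazine-2,5-dicarboxylate, the head-to-tail dimer of one glycine aldimine and the most stable isomer of that ring. One operation then expels both nitrogens as N2 through isodiazenes, contracting the piperazine via a pyrrolidine to the cyclobutane. The diequatorial 2,6- and 3,5-cis pairs become the cis edges and the 2,3-trans pairs remain the trans edges, so the less stable cyclobutane epimer is obtained from a thermodynamically controlled six-membered ring.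

Key step: step 3

Remark: the ester groups are spectators and are taken as benzyl. The centrosymmetric cyclobutane is expected to be less stable than its epimer at a carbonyl-bearing carbon (two against three pseudo-equatorial substituents), so the esters are removed by neutral hydrogenolysis and the only base after step 3 acts at −78 °C. Labels C1–C4 above and in step 3 are text labels, not locants of the systematic names. Compounds 4 and 6 are racemic (one enantiomer drawn); the other stereodefined compounds are achiral.

Step 1
Reactants: 1 veratraldehyde (3,4-dimethoxybenzaldehyde); 2 glycine benzyl ester hydrochloride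
Product: 3 benzyl (E)-N-(3,4-dimethoxybenzylidene)glycinate
Conditions: Et3N, MgSO4, CH2Cl2, 23 °C; filter, concentrate, use crude
Reagents that add atoms: none
Why: Schiff-base condensation of a primary amine with an aromatic aldehyde, driven by removal of water, should give only the E aldimine and leaves the ester untouched.

Step 2
Reactants: 3 benzyl (E)-N-(3,4-dimethoxybenzylidene)glycinate (two molecules)
Product: 5 dibenzyl 3,6-bis(3,4-dimethoxyphenyl)piperazine-2,5-dicarboxylate (2,3-trans/2,5-trans/2,6-cis; all-equatorial; centrosymmetric), via open-chain Mannich adduct 4 (not isolated)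
Conditions: LiBr, DBU, THF, 23 → 50 °C, N2; product collected by crystallisation
Reagents that add atoms: none
Why: Head-to-tail formal [3+3] dimerisation of the N-lithiated azomethine ylide by two Mannich additions (intermolecular to 4, then 6-endo-trig closure of the chelated glycinate enolate onto the remaining aldimine); because these additions and the competing aminal closure are reversible under the conditions, the four new stereocentres should settle under thermodynamic control in the chair with all substituents equatorial, which is the 2,3-trans/2,6-cis centrosymmetric isomer.

Step 3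
Reactants: 5 dibenzyl 3,6-bis(3,4-dimethoxyphenyl)piperazine-2,5-dicarboxylate (all-equatorial)
Product: 7 dibenzyl 2,4-bis(3,4-dimethoxyphenyl)cyclobutane-1,3-dicarboxylate (1α,2α,3β,4β; centrosymmetric), via pyrrolidine diester 6 (not isolated)
Conditions: N-(benzyloxy)-N-(pivaloyloxy)-4-(trifluoromethyl)benzamide (3.5 equiv, two portions), THF, 45 °C, N2
Reagents that add atoms: none
Why: Proposed new method: each NH attacks the amide nitrogen of the anomeric amide with loss of pivalate, the N-benzyloxy hydrazide so formed expels benzyl 4-(trifluoromethyl)benzoate to give an isodiazene, and loss of N2 leaves a singlet biradical that recombines, so that 5 gives pyrrolidine 6 (bond between piperazine C2 and C6) and 6 gives 7 (bond between former C3 and C5), that is, the cyclobutane edges C4–C1 and C2–C3. The closest known reaction types are the nitrogen deletion of secondary amines with this reagent and the contraction of 2-aryl pyrrolidine esters to cyclobutanes through isodiazenes; a twofold deletion from a piperazine, and the first contraction with a second NH in the ring, are without precedent. The four-membered ring closes by collapse of a 1,4-biradical with a benzylic and an α-alkoxycarbonyl terminus, after the transient five-membered ring has closed in the same way from a 1,5-biradical. Each of the four cyclobutane stereocentres is controlled by the configuration of the piperazine carbon it comes from, because each C–C bond forms with retention where nitrogen leaves, so the diequatorial 2,6-cis and 3,5-cis pairs of 5 become the two cis edges and the 2,3-trans and 5,6-trans pairs stay as the trans edges. The step needs recombination to be faster than bond rotation, hydrogen transfer and β-scission to cinnamates; this is secured by the singlet state, by radical stabilisation at both termini and by the ring that holds them close, and the portionwise addition should let the second isodiazene form after the first contraction.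

Step 4
Reactants: 7 dibenzyl 2,4-bis(3,4-dimethoxyphenyl)cyclobutane-1,3-dicarboxylate
Product: 8 (1α,2α,3β,4β)-2,4-bis(3,4-dimethoxyphenyl)cyclobutane-1,3-dicarboxylic acid
Conditions: H2 (1 atm), Pd/C (10 wt%), EtOAc–MeOH, 23 °C
Reagents that add atoms: none
Why: Hydrogenolysis of the benzyl esters is neutral, so the enolisable ring carbons never meet a base and the configuration fixed in step 3 is kept, while the aryl ethers and the cyclobutane are inert under these conditions.

Step 5
Reactants: 8 (1α,2α,3β,4β)-2,4-bis(3,4-dimethoxyphenyl)cyclobutane-1,3-dicarboxylic acid; 9 5,6-dihydropyridin-2(1H)-one (two molecules)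
Product: 11 1,1'-{[(1α,2α,3β,4β)-2,4-bis(3,4-dimethoxyphenyl)cyclobutane-1,3-diyl]dicarbonyl}bis(5,6-dihydropyridin-2(1H)-one) (CNP0199212.1), via bis(acid chloride) 10 (not isolated)
Conditions: (COCl)2, DMF (cat.), CH2Cl2, 0 → 23 °C, evaporate; then 9 (2.2 equiv), LiN(SiMe3)2 (2.1 equiv), THF, −78 °C, add 10, −78 °C, quench AcOH
Reagents that add atoms: none
Why: Acid chloride formation with oxalyl chloride (chloroiminium catalysis, no base) followed by twofold N-acylation of the lithium lactamide, one lactam unit per acyl chloride and the usual way to N-acyl-5,6-dihydropyridin-2-ones, should join both imides at −78 °C before any enolisation of the ring α-carbons, so no stereocentre is touched.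

Compound list
1 | veratraldehyde (3,4-dimethoxybenzaldehyde) | COc1ccc(C=O)cc1OC | starting material
2 | glycine benzyl ester hydrochloride | Cl.NCC(=O)OCc1ccccc1 | starting material
3 | benzyl (E)-N-(3,4-dimethoxybenzylidene)glycinate | COc1ccc(/C=N/CC(=O)OCc2ccccc2)cc1OC | intermediate
4 | benzyl 3-{[2-(benzyloxy)-2-oxoethyl]amino}-2-{[(E)-(3,4-dimethoxyphenyl)methylidene]amino}-3-(3,4-dimethoxyphenyl)propanoate, the diastereomer that becomes 2,3-trans in the ring (racemic; one enantiomer drawn) | COc1ccc(/C=N/[C@H](C(=O)OCc2ccccc2)[C@@H](c2ccc(OC)c(OC)c2)NCC(=O)OCc2ccccc2)cc1OC | intermediate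
5 | dibenzyl 3,6-bis(3,4-dimethoxyphenyl)piperazine-2,5-dicarboxylate, 2,3-trans/2,5-trans/2,6-cis, all substituents equatorial, centrosymmetric | N1[C@H](C(=O)OCc2ccccc2)[C@@H](c2ccc(OC)c(OC)c2)N[C@@H](C(=O)OCc2ccccc2)[C@@H]1c1ccc(OC)c(OC)c1 | intermediate
6 | dibenzyl 3,5-bis(3,4-dimethoxyphenyl)pyrrolidine-2,4-dicarboxylate, 2,5-cis/2,3-trans/3,4-cis/4,5-trans (racemic; one enantiomer drawn) | N1[C@@H](C(=O)OCc2ccccc2)[C@H](c2ccc(OC)c(OC)c2)[C@H](C(=O)OCc2ccccc2)[C@H]1c1ccc(OC)c(OC)c1 | intermediate
7 | dibenzyl (1α,2α,3β,4β)-2,4-bis(3,4-dimethoxyphenyl)cyclobutane-1,3-dicarboxylate, centrosymmetric | COc1ccc([C@H]2[C@H](C(=O)OCc3ccccc3)[C@H](c3ccc(OC)c(OC)c3)[C@H]2C(=O)OCc2ccccc2)cc1OC | intermediate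
8 | (1α,2α,3β,4β)-2,4-bis(3,4-dimethoxyphenyl)cyclobutane-1,3-dicarboxylic acid | COc1ccc([C@H]2[C@H](C(=O)O)[C@H](c3ccc(OC)c(OC)c3)[C@H]2C(=O)O)cc1OC | intermediate
9 | 5,6-dihydropyridin-2(1H)-one | O=C1C=CCCN1 | starting material
10 | (1α,2α,3β,4β)-2,4-bis(3,4-dimethoxyphenyl)cyclobutane-1,3-dicarbonyl dichloride | COc1ccc([C@H]2[C@H](C(=O)Cl)[C@H](c3ccc(OC)c(OC)c3)[C@H]2C(=O)Cl)cc1OC | intermediate
11 | 1,1'-{[(1α,2α,3β,4β)-2,4-bis(3,4-dimethoxyphenyl)cyclobutane-1,3-diyl]dicarbonyl}bis(5,6-dihydropyridin-2(1H)-one), CNP0199212.1 | COc1ccc([C@H]2[C@H](C(=O)N3CCC=CC3=O)[C@H](c3ccc(OC)c(OC)c3)[C@H]2C(=O)N2CCC=CC2=O)cc1OC | target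

Total steps: 5. Longest linear sequence: 5 (1 or 2 → 3 → 5 → 7 → 8 → 11).

Steps most likely to fail

Step 3. Several processes can defeat it:
- The longer-lived 1,5-biradical of the first deletion may rotate before it closes, which loses a cis edge.
- It may transfer a hydrogen atom and end as an open-chain enamino ester.
- The 1,4-biradical of the second deletion may cleave to two cinnamate molecules.
- An isodiazene next to the ester-bearing C–H may tautomerise to a hydrazone.
- The doubly α-branched nitrogen may attack the reagent too slowly.

The fallback uses known chemistry only, sets out from 1 and comes back at 8. Knoevenagel–Doebner condensation of 1 with malonic acid (pyridine, piperidine cat., 90 °C) should give (E)-3-(3,4-dimethoxyphenyl)acrylic acid F1. UV irradiation of the crystalline, head-to-tail packed form of F1 is the classical topochemical [2+2] photodimerisation of a cinnamic acid and should give the centrosymmetric diacid 8 directly, provided the photoreactive crystal form is obtained. Step 5 then follows unchanged.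

Step 2. The second ring closure may run through nitrogen (aminal formation to the five-membered imidazolidine) and hold the material there, or equilibration through retro-Mannich steps may be too slow to funnel the mixture into one diastereomer. The fallback gives up the six-membered ring and enters at the five-membered intermediate; it sets out from 1 and 3 and comes back at 6. Z-selective Horner–Wadsworth–Emmons olefination of 1 with benzyl 2-(diphenoxyphosphoryl)acetate (NaH, THF, −78 °C) should give benzyl (Z)-3-(3,4-dimethoxyphenyl)acrylate F2. A [3+2] cycloaddition of the metalated azomethine ylide of 3 to F2 (Cu(CH3CN)4PF6, a bulky bisphosphine, Et3N, THF) under exo control should then give pyrrolidine 6. The Z alkene sets 3,4-cis, the chelated W-shaped ylide sets 2,5-cis, and exo approach sets 2,3-trans and 4,5-trans. The endo adduct would lead to the wrong cyclobutane, so the relative configuration of the adduct has to be secured before use. Isolated 6 then needs only one nitrogen deletion under the step 3 conditions, the half of the key step with direct precedent, to reach 7.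

Step 5. The lactamide is a base: it may enolise the acid chloride (through the ketene) or the imide product, which epimerises the carbonyl-bearing ring carbons towards the more stable isomer. The fallback replaces anionic acylation by a base-free silyl transfer; it sets out from 9 (with 10 made as in step 5) and comes back at 11. Silylation of 9 (Me3SiCl, Et3N, toluene) should give 1-(trimethylsilyl)-5,6-dihydropyridin-2(1H)-one F3. Heating two equivalents of F3 with 10 in toluene should acylate nitrogen with loss of Me3SiCl, with no species present that can deprotonate the ring.

Further compounds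
F1 | step 3 | (E)-3-(3,4-dimethoxyphenyl)acrylic acid | COc1ccc(/C=C/C(=O)O)cc1OC
F2 | step 2 | benzyl (Z)-3-(3,4-dimethoxyphenyl)acrylate | COc1ccc(/C=C\C(=O)OCc2ccccc2)cc1OC
F3 | step 5 | 1-(trimethylsilyl)-5,6-dihydropyridin-2(1H)-one | C[Si](C)(C)N1CCC=CC1=O
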